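**Retrosynthetic overview**
1. No ring has to be built: the upper unit is bought whole as (+)-dihydromyricetin 1 (rings A, B, C and C2/C3 in place), whose C4 ketone is reduced to the flavan-3,4-diol 2.
2. The lower unit is bought whole as (−)-epicatechin 3 and used unprotected.
3. The only disconnection is the C4–C8 interflavan bond, cut to the C4 benzylic cation 4 (from 2 under mild acid) and C8 of 3; forming it is the last step and gives the target 5.
4. Four stereocentres are bought (C2 and C3 of each unit); the fifth, upper C4 (S, 4α, trans to the C3–OH), is set by substrate control in the coupling.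
5. Order: C4=O reduction, then C4–C8 Friedel–Crafts coupling; no protecting groups.

Assumption: the SMILES is read as gallocatechin-(4α→8)-epicatechin (upper unit 2R,3S,4S with the pyrogallol ring B; lower unit 2R,3R), and (+)-dihydromyricetin and (−)-epicatechin are taken as commercial single enantiomers.

**Step 1**
Reactants: 1 (+)-dihydromyricetin [(2R,3R)-3,5,7-trihydroxy-2-(3,4,5-trihydroxyphenyl)chroman-4-one]
Product: 2 (2R,3S,4R)-leucodelphinidin [2,3-trans-3,4-trans-2-(3,4,5-trihydroxyphenyl)chromane-3,4,5,7-tetrol]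
Conditions: NaBH4 (4 equiv), EtOH, N2, 0 °C to rt, 1 h; AcOH/H2O to pH 6 at 0 °C; EtOAc extraction, evaporate below 30 °C, use at once
Reagents that add atoms: none
Why: Borohydride reduction of the C4 ketone leaves C2 and C3 of 1 untouched, and axial hydride delivery gives the all-equatorial 3,4-trans diol (4R), a centre that is erased again in step 2.

**Step 2**
Reactants: 2 (2R,3S,4R)-leucodelphinidin; 3 (−)-epicatechin [(2R,3R)-2-(3,4-dihydroxyphenyl)chromane-3,5,7-triol], 4 equiv
Product: 5 gallocatechin-(4α→8)-epicatechin, via gallocatechin C4 cation 4 (not isolated)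
Conditions: degassed H2O/EtOH 9:1, AcOH to pH 4.5, N2, dark, rt, 4–16 h; EtOAc extraction; Sephadex LH-20 (EtOH), then preparative reversed-phase HPLC; excess 3 recovered
Reagents that add atoms: none
Why: In this acid-catalysed SN1/Friedel–Crafts alkylation (biomimetic flavan-3,4-diol condensation) the C4–OH ionises to cation 4, stabilised by the ring A oxygens, and C8 of 3, the more nucleophilic and less hindered position of its phloroglucinol ring, attacks anti to the C3–OH to set C4 as S (4α, 3,4-trans), while the excess of 3 holds the reaction at the dimer.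

**Compound list**
1 | (+)-dihydromyricetin, (2R,3R) | Oc1cc(O)c2c(c1)O[C@H](c1cc(O)c(O)c(O)c1)[C@@H](O)C2=O | starting material
2 | (2R,3S,4R)-leucodelphinidin, 2,3-trans-3,4-trans flavan-3,4-diol | Oc1cc(O)c2c(c1)O[C@H](c1cc(O)c(O)c(O)c1)[C@@H](O)[C@@H]2O | intermediate
3 | (−)-epicatechin, (2R,3R) | Oc1cc(O)c2c(c1)O[C@H](c1ccc(O)c(O)c1)[C@H](O)C2 | starting material
4 | (2R,3S)-gallocatechin C4 cation (protonated ring A quinone methide), not isolated | Oc1cc(O)c2c(c1)O[C@H](c1cc(O)c(O)c(O)c1)[C@@H](O)[CH+]2 | intermediate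
5 | gallocatechin-(4α→8)-epicatechin, (2R,3S,4S)-4-[(2R,3R)-2-(3,4-dihydroxyphenyl)-3,5,7-trihydroxychroman-8-yl]-2-(3,4,5-trihydroxyphenyl)chromane-3,5,7-triol | Oc1cc(O)c2c(c1)O[C@H](c1cc(O)c(O)c(O)c1)[C@@H](O)[C@@H]2c1c(O)cc(O)c2c1O[C@H](c1ccc(O)c(O)c1)[C@H](O)C2 | target

**Totals**
Total step count: 2. Longest linear sequence: 2 steps (1 → 2 → 5).

**Steps most likely to fail**
The route has only two steps, so both are given, the riskier first.

Step 2 (coupling). Both partners are free polyphenols, so trimers, the 4→6 regioisomer and some 4β epimer can lower the isolated yield of 5 or co-elute with it. The fallback is a benzyl-protected Lewis-acid coupling that sets out from 1 and 3 and comes back at 5. The five phenols of 1 are benzylated (BnBr, K2CO3, DMF, rt, short reaction time to avoid C2 epimerisation) to 5,7,3',4',5'-penta-O-benzyl-(2R,3R)-dihydromyricetin F1. NaBH4 (THF/EtOH, 0 °C) then gives (2R,3S,4R)-5,7,3',4',5'-penta-O-benzyl-leucodelphinidin F2, a stable diol. Compound 3 is benzylated in the same way to 5,7,3',4'-tetra-O-benzyl-(−)-epicatechin F3. F2 and F3 (3 equiv) are joined with TiCl4 in CH2Cl2 at 0 °C to nona-O-benzyl-gallocatechin-(4α→8)-epicatechin F4. This coupling is C8-selective because C6 of F3 is flanked by two benzyloxy groups, and it is 3,4-trans by attack anti to the C3–OH. Hydrogenolysis (H2, Pd(OH)2/C, THF/MeOH/H2O, rt) removes the nine benzyl groups and gives 5.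

Step 1 (reduction and handling of 2). The free diol with its pyrogallol ring may oxidise in the basic borohydride medium or self-condense on work-up before it can be used.

**Further compounds**
F1 | step 2 | 5,7,3',4',5'-penta-O-benzyl-(2R,3R)-dihydromyricetin | c1ccccc1COc1cc(OCc3ccccc3)c2c(c1)O[C@H](c1cc(OCc3ccccc3)c(OCc3ccccc3)c(OCc3ccccc3)c1)[C@@H](O)C2=O
F2 | step 2 | (2R,3S,4R)-5,7,3',4',5'-penta-O-benzyl-leucodelphinidin | c1ccccc1COc1cc(OCc3ccccc3)c2c(c1)O[C@H](c1cc(OCc3ccccc3)c(OCc3ccccc3)c(OCc3ccccc3)c1)[C@@H](O)[C@@H]2O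
F3 | step 2 | 5,7,3',4'-tetra-O-benzyl-(−)-epicatechin | c1ccccc1COc1cc(OCc3ccccc3)c2c(c1)O[C@H](c1ccc(OCc3ccccc3)c(OCc3ccccc3)c1)[C@H](O)C2
F4 | step 2 | nona-O-benzyl-gallocatechin-(4α→8)-epicatechin | c1ccccc1COc1cc(OCc3ccccc3)c2c(c1)O[C@H](c1cc(OCc3ccccc3)c(OCc3ccccc3)c(OCc3ccccc3)c1)[C@@H](O)[C@@H]2c1c(OCc3ccccc3)cc(OCc3ccccc3)c2c1O[C@H](c1ccc(OCc3ccccc3)c(OCc3ccccc3)c1)[C@H](O)C2
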